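A direct plan would carry the whole C20 chain in from geranylgeraniol: asymmetric hydrogenation would set C13, oxidation and esterification would give the C15 methyl ester, SeO2 would oxidise the terminal E-methyl group, and asymmetric epoxidation and acylation with senecioic acid would give the epoxy polyene A1.
A Cp2TiCl (trivalent titanium) radical cascade would then close ring A and ring B at once to the 3-hydroxy-labd-8(17)-ene A2; removal of the C3 oxygen would give A3, and hydration of the exocyclic alkene followed by selective saponification of the methyl ester would end the route.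
Its weakest steps would be these.
(a) The radical bicyclisation A1 → A2: a cascade of modest efficiency would be run on material that already carries two asymmetric steps, the conjugated senecioate is itself a radical acceptor, and the C3 hydroxyl it leaves is absent from the target, so that two more steps (thionocarbonate, Bu3SnH) would do nothing but remove it.
(b) The hydration of the 8(17)-alkene of A3 by oxymercuration–demercuration: the C8 carbinol would be set last, on the most precious material, by a facial bias alone, with Hg(OAc)2 and alkaline NaBH4 in the presence of two esters.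
(c) The allylic oxidation with SeO2: one methyl group among three alike trisubstituted alkenes would have to be picked out, and the reaction stopped at partial conversion with recycling.

The retrosynthesis takes off the O18 senecioate and the C15 ester group, then cuts the C8–C9 bond of ring B, then C9=C11 (Horner–Wadsworth–Emmons reaction, which brings in C11–C16 with C13 from (S)-4-methyloxolan-2-one); what remains is ring A alone.
Feature used: in ring A, C4 and C10 are both quaternary and both carry an axial methyl group, on either side of C5–H, so ring A has a local mirror plane through C5 and C2; ring A of natural (+)-dehydroabietic acid, read with C4 and C10 exchanged, is therefore ring A of this ent-labdane with its equatorial C18.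
In that reading the carboxyl carbon of the resin acid becomes C9, its C6–C8 stay C6–C8, and the aromatic carbon on the other quaternary centre becomes C18; ozonolysis of the arene sets these arms free, and C4, C5 and C10 never have to be made.
Ring A thus exists first and ring B is closed last, by the key step: C8 bears the hydroxyl and a methyl group and C9 a hydrogen and the C11 methylene, the pattern left when a ketyl at C8 (from the C17–C8 methyl ketone, SmI2) adds 6-exo to C9 of a C9=C11 vinyl sulfone; C8 and C9 are set together and the sulfone is cut off in the same flask.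
There is no polyene cascade, no oxygen at C3 to be removed, no allylic oxidation and no hydration of an 8(17)-alkene, and the two ester groups are told apart by a fluoride-labile ester, not by a selective saponification.

Key step: step 11

Remark: labdane numbering is used throughout, also for the monocyclic ring A compounds (C18 = equatorial CH2O carbon on C4, C19 = axial methyl on C4, C20 = methyl on C10, C17 = methyl on C8); (+)-dehydroabietic acid and (S)-4-methyloxolan-2-one are assumed to be bought enantiopure.

Step 1
Reactants: 1 (+)-dehydroabietic acid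
Product: 2 dehydroabietinol
Conditions: LiAlH4 (2 equiv), THF, 0 °C to reflux; then H2O, 15% aq. NaOH
Reagents that add atoms: none
Why: LiAlH4 reduction of the hindered tertiary carboxylic acid to the neopentyl alcohol touches no stereocentre and lowers the oxidation level of the carbon that will become C9 before the second carboxyl (the future C18) is created on the other quaternary carbon, so that the two arms, which alone carry the chirality of the later ring A fragment, can never become alike.

Step 2
Reactants: 2 dehydroabietinol
Product: 3 dehydroabietyl acetate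
Conditions: Ac2O (1.5 equiv), pyridine, DMAP (cat.), CH2Cl2, rt
Reagents that add atoms: acetic anhydride, CC(=O)OC(C)=O
Why: Acetylation (DMAP-catalysed acyl transfer) masks the alcohol against ozone and peracid, and the acetate needs no step of its own for removal because the Grignard reagent of step 5 cleaves it.

Step 3
Reactants: 3 dehydroabietyl acetate
Product: 4 (1S,2S,3R)-3-(acetoxymethyl)-2-(2-carboxyethyl)-1,3-dimethylcyclohexane-1-carboxylic acid
Conditions: O3/O2, CH2Cl2–AcOH 1:1, 0 °C, until the arene is consumed; then 30% H2O2, HCO2H, 40 °C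
Reagents that add atoms: ozone, [O-][O+]=O; hydrogen peroxide, OO
Why: Exhaustive ozonolysis of the electron-rich trialkylbenzene ring with oxidative work-up (arene degradation to carboxylic acids) cuts the ring away from both of its anchor atoms, so that a carboxyl is left on the quaternary carbon (future C18) and another at the end of the CH2CH2 arm (future C8, with C6 and C7), while the isopropyl-bearing carbons are lost as small acids and the three stereocentres of ring A stay as they are.

Step 4
Reactants: 4 (1S,2S,3R)-3-(acetoxymethyl)-2-(2-carboxyethyl)-1,3-dimethylcyclohexane-1-carboxylic acid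
Product: 5 (1S,2S,3R)-3-(acetoxymethyl)-2-{3-[methoxy(methyl)amino]-3-oxopropyl}-1,3-dimethylcyclohexane-1-carboxylic acid
Conditions: CDI (1.1 equiv), THF, 0 °C; then MeNHOMe·HCl (1.3 equiv), Et3N (1.3 equiv), rt
Reagents that add atoms: N,O-dimethylhydroxylamine hydrochloride, CNOC.Cl
Why: Chemoselective Weinreb amide formation, in which CDI and the amine reach the unhindered primary carboxyl far faster than the tertiary carboxyl on the quaternary ring carbon, so that only the future C8 is activated.

Step 5
Reactants: 5 (1S,2S,3R)-3-(acetoxymethyl)-2-{3-[methoxy(methyl)amino]-3-oxopropyl}-1,3-dimethylcyclohexane-1-carboxylic acid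
Product: 6 (1S,2S,3R)-3-(hydroxymethyl)-1,3-dimethyl-2-(3-oxobutyl)cyclohexane-1-carboxylic acid
Conditions: MeMgBr (5 equiv), THF, −20 °C to rt; then aq. NH4Cl, citric acid to pH 4, 0 °C
Reagents that add atoms: methylmagnesium bromide, C[Mg]Br
Why: Weinreb ketone synthesis, in which MeMgBr adds once to the amide to give the C17–C8 methyl ketone through the stable chelated tetrahedral adduct, cleaves the acetate in the same flask and leaves the tertiary carboxylate as an unreactive magnesium salt; the cold work-up at pH 4 avoids lactonisation of the hydroxy acid.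

Step 6
Reactants: 6 (1S,2S,3R)-3-(hydroxymethyl)-1,3-dimethyl-2-(3-oxobutyl)cyclohexane-1-carboxylic acid
Product: 7 (1S,2S,3R)-3-formyl-1,3-dimethyl-2-(3-oxobutyl)cyclohexane-1-carboxylic acid
Conditions: Dess–Martin periodinane (1.5 equiv), CH2Cl2, 0 °C to rt
Reagents that add atoms: none
Why: Dess–Martin oxidation of the neopentyl alcohol to the aldehyde (future C9) in a water-free medium stops at the aldehyde, which has no α-hydrogen, so that it is not carried on to a second carboxyl (that would make the fragment meso).

Step 7
Reactants: 8 (4S)-4-methyloxolan-2-one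
Product: 10 (3S)-4-iodo-3-methylbutanoic acid, via trimethylsilyl ester 9 (not isolated)
Conditions: Me3SiI (1.3 equiv), CH2Cl2, rt to 40 °C; then H2O, 0 °C
Reagents that add atoms: iodotrimethylsilane, C[Si](C)(C)I
Why: Ring opening of the lactone by Me3SiI, in which silylation of the carbonyl oxygen is followed by SN2 attack of iodide at the O–CH2 carbon, gives the iodo acid after hydrolysis of the silyl ester; the stereocentre (future C13) takes no part.

Step 8
Reactants: 10 (3S)-4-iodo-3-methylbutanoic acid
Product: 11 2-(trimethylsilyl)ethyl (3S)-4-iodo-3-methylbutanoate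
Conditions: Me3SiCH2CH2OH (1.2 equiv), DCC (1.1 equiv), DMAP (0.1 equiv), CH2Cl2, 0 °C
Reagents that add atoms: 2-(trimethylsilyl)ethanol, C[Si](C)(C)CCO
Why: Steglich esterification at 0 °C is faster than relactonisation of the γ-iodo acid and installs an ester that fluoride will cleave at the end without touching a conjugated ester.

Step 9
Reactants: 11 2-(trimethylsilyl)ethyl (3S)-4-iodo-3-methylbutanoate; 12 diethyl [(phenylsulfonyl)methyl]phosphonate
Product: 13 2-(trimethylsilyl)ethyl (3S)-5-(diethoxyphosphoryl)-3-methyl-5-(phenylsulfonyl)pentanoate (both C5 epimers)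
Conditions: NaH (1.05 equiv), DMF, 0 °C; then 11, 50 °C
Reagents that add atoms: none
Why: SN2 C-alkylation of the sodium salt of the doubly stabilised sulfonyl phosphonate by the primary iodide builds the reagent that holds C11–C16; the new stereocentre at the future C11 need not be controlled because this carbon ends as CH2.

Step 10
Reactants: 7 (1S,2S,3R)-3-formyl-1,3-dimethyl-2-(3-oxobutyl)cyclohexane-1-carboxylic acid; 13 2-(trimethylsilyl)ethyl (3S)-5-(diethoxyphosphoryl)-3-methyl-5-(phenylsulfonyl)pentanoate
Product: 14 (1S,2S,3R)-1,3-dimethyl-3-{(4S)-4-methyl-6-oxo-2-(phenylsulfonyl)-6-[2-(trimethylsilyl)ethoxy]hex-1-en-1-yl}-2-(3-oxobutyl)cyclohexane-1-carboxylic acid (E/Z mixture)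
Conditions: 13 (1.3 equiv), NaH (2.4 equiv), THF, 0 °C, then 7, 0 to 50 °C; then 1 M HCl to pH 3
Reagents that add atoms: none
Why: Horner–Wadsworth–Emmons olefination, in which the phosphonate carbanion adds to the non-enolisable aldehyde much faster than to the methyl ketone and the adduct loses diethyl phosphate, forms C9=C11 and brings in the whole side chain with the C13 stereocentre and the sulfone as acceptor group; the alkene geometry need not be controlled.

Step 11
Reactants: 14 (1S,2S,3R)-1,3-dimethyl-3-{(4S)-4-methyl-6-oxo-2-(phenylsulfonyl)-6-[2-(trimethylsilyl)ethoxy]hex-1-en-1-yl}-2-(3-oxobutyl)cyclohexane-1-carboxylic acid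
Product: 16 (4S,5S,8S,9S,10R,13R)-8-hydroxylabdane-15,18-dioic acid 15-[2-(trimethylsilyl)ethyl] ester, via C11 sulfone 15 (not isolated)
Conditions: SmI2 (3 equiv, 0.1 M in THF), MeOH (4 equiv), THF, −78 to 0 °C; then HMPA (12 equiv), SmI2 (5 equiv), −20 °C to rt; aq. KNaC4H4O6, pH 3
Reagents that add atoms: none
Why: SmI2 reduces the methyl ketone to a samarium-bound ketyl at C8, which adds in the 6-exo-trig mode to C9, the β-carbon of the vinyl sulfone; the α-sulfonyl radical at C11 takes a second electron and a proton to give 15, and after HMPA is added two more electrons cleave the C11–S bond, so that both alkene isomers of 14 and both C11 epimers of 15 end as the same CH2 group. The closest known reaction types are the SmI2 ketyl–olefin cyclisation onto electron-poor alkenes and the SmI2/HMPA desulfonylation of alkyl phenyl sulfones. Ring B closes through a chair transition state fused trans to ring A, since only the ring A conformer with both methyl groups axial and the C9 and C6 arms equatorial can bring C8 to C9, and C5 and C10 are already fixed. C9 is set by the acceptor alkene lying equatorial on that chair (side chain equatorial, 9S), and C8 by the bulky trivalent samarium alkoxide taking the equatorial site away from the axial C20 methyl, which leaves C17 axial and the hydroxyl trans to the side chain (8S). The step needs the ketone to be reduced in preference to the ester and the carboxylic acid, which SmI2 does not touch at −78 °C, and needs the radical addition to outrun simple reduction, which the activated acceptor and the six-membered chair should secure.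

Step 12
Reactants: 16 (4S,5S,8S,9S,10R,13R)-8-hydroxylabdane-15,18-dioic acid 15-[2-(trimethylsilyl)ethyl] ester
Product: 17 2-(trimethylsilyl)ethyl (4S,5S,8S,9S,10R,13R)-8,18-dihydroxylabdan-15-oate
Conditions: BH3·SMe2 (4 equiv), THF, 0 °C to rt; then MeOH
Reagents that add atoms: none
Why: Borane reduction, in which the free carboxylic acid is reduced through its acyloxyborane far faster than the ester, gives the neopentyl C18 alcohol and leaves C15 and all stereocentres untouched.

Step 13
Reactants: 17 2-(trimethylsilyl)ethyl (4S,5S,8S,9S,10R,13R)-8,18-dihydroxylabdan-15-oate; 18 3-methylbut-2-enoic acid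
Product: 19 2-(trimethylsilyl)ethyl (4S,5S,8S,9S,10R,13R)-8-hydroxy-18-[(3-methylbut-2-enoyl)oxy]labdan-15-oate
Conditions: EDC·HCl (1.5 equiv), DMAP (0.3 equiv), CH2Cl2, 0 °C to rt
Reagents that add atoms: none
Why: Steglich-type esterification (carbodiimide, DMAP) acylates the primary C18 alcohol while the hindered tertiary C8 alcohol stays free, and the use of the acid in place of the acid chloride and an amine avoids deconjugation through a vinylketene.

Step 14
Reactants: 19 2-(trimethylsilyl)ethyl (4S,5S,8S,9S,10R,13R)-8-hydroxy-18-[(3-methylbut-2-enoyl)oxy]labdan-15-oate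
Product: 21 (4S,5S,8S,9S,10R,13R)-8-hydroxy-18-[(3-methylbut-2-enoyl)oxy]labdan-15-oic acid, via tetrabutylammonium carboxylate 20 (not isolated)
Conditions: Bu4NF (3 equiv), THF, 0 °C to rt; then 1 M HCl to pH 3, 0 °C
Reagents that add atoms: none
Why: Fluoride-induced fragmentation of the 2-(trimethylsilyl)ethyl ester (attack at silicon, loss of ethene) frees the C15 carboxylate under conditions that leave the conjugated C18 ester and the tertiary alcohol untouched, and mild acidification gives the acid.

## Compound list

1 | (+)-dehydroabietic acid, (1R,4aS,10aR)-1,4a-dimethyl-7-(propan-2-yl)-1,2,3,4,4a,9,10,10a-octahydrophenanthrene-1-carboxylic acid | CC(C)c1ccc2c(c1)CC[C@@H]1[C@]2(C)CCC[C@@]1(C)C(=O)O | starting material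
2 | dehydroabietinol, [(1R,4aS,10aR)-1,4a-dimethyl-7-(propan-2-yl)-1,2,3,4,4a,9,10,10a-octahydrophenanthren-1-yl]methanol | CC(C)c1ccc2c(c1)CC[C@@H]1[C@]2(C)CCC[C@@]1(C)CO | intermediate
3 | dehydroabietyl acetate, [(1R,4aS,10aR)-1,4a-dimethyl-7-(propan-2-yl)-1,2,3,4,4a,9,10,10a-octahydrophenanthren-1-yl]methyl acetate | CC(C)c1ccc2c(c1)CC[C@@H]1[C@]2(C)CCC[C@@]1(C)COC(C)=O | intermediate
4 | (1S,2S,3R)-3-(acetoxymethyl)-2-(2-carboxyethyl)-1,3-dimethylcyclohexane-1-carboxylic acid | OC(=O)CC[C@@H]1[C@](C(=O)O)(C)CCC[C@@]1(C)COC(C)=O | intermediate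
5 | (1S,2S,3R)-3-(acetoxymethyl)-2-{3-[methoxy(methyl)amino]-3-oxopropyl}-1,3-dimethylcyclohexane-1-carboxylic acid | CON(C)C(=O)CC[C@@H]1[C@](C(=O)O)(C)CCC[C@@]1(C)COC(C)=O | intermediate
6 | (1S,2S,3R)-3-(hydroxymethyl)-1,3-dimethyl-2-(3-oxobutyl)cyclohexane-1-carboxylic acid | CC(=O)CC[C@@H]1[C@](C(=O)O)(C)CCC[C@@]1(C)CO | intermediate
7 | (1S,2S,3R)-3-formyl-1,3-dimethyl-2-(3-oxobutyl)cyclohexane-1-carboxylic acid | CC(=O)CC[C@@H]1[C@](C(=O)O)(C)CCC[C@@]1(C)C=O | intermediate
8 | (4S)-4-methyloxolan-2-one [(S)-3-methyl-γ-butyrolactone] | O=C1C[C@H](C)CO1 | starting material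
9 | trimethylsilyl (3S)-4-iodo-3-methylbutanoate | IC[C@@H](C)CC(=O)O[Si](C)(C)C | intermediate (not isolated)
10 | (3S)-4-iodo-3-methylbutanoic acid | IC[C@@H](C)CC(=O)O | intermediate
11 | 2-(trimethylsilyl)ethyl (3S)-4-iodo-3-methylbutanoate | IC[C@@H](C)CC(=O)OCC[Si](C)(C)C | intermediate
12 | diethyl [(phenylsulfonyl)methyl]phosphonate | CCOP(=O)(OCC)CS(=O)(=O)c1ccccc1 | starting material
13 | 2-(trimethylsilyl)ethyl (3S)-5-(diethoxyphosphoryl)-3-methyl-5-(phenylsulfonyl)pentanoate (both C5 epimers) | CCOP(=O)(OCC)C(S(=O)(=O)c1ccccc1)C[C@@H](C)CC(=O)OCC[Si](C)(C)C | intermediate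
14 | (1S,2S,3R)-1,3-dimethyl-3-{(4S)-4-methyl-6-oxo-2-(phenylsulfonyl)-6-[2-(trimethylsilyl)ethoxy]hex-1-en-1-yl}-2-(3-oxobutyl)cyclohexane-1-carboxylic acid (E/Z mixture) | CC(=O)CC[C@@H]1[C@](C(=O)O)(C)CCC[C@@]1(C)C=C(S(=O)(=O)c1ccccc1)C[C@@H](C)CC(=O)OCC[Si](C)(C)C | intermediate
15 | (4S,5S,8S,9S,10R,13S)-8-hydroxy-11-(phenylsulfonyl)labdane-15,18-dioic acid 15-[2-(trimethylsilyl)ethyl] ester (both C11 epimers) | OC(=O)[C@@]1(C)CCC[C@]2(C)[C@@H]1CC[C@](C)(O)[C@H]2C(S(=O)(=O)c1ccccc1)C[C@@H](C)CC(=O)OCC[Si](C)(C)C | intermediate (not isolated)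
16 | (4S,5S,8S,9S,10R,13R)-8-hydroxylabdane-15,18-dioic acid 15-[2-(trimethylsilyl)ethyl] ester | OC(=O)[C@@]1(C)CCC[C@]2(C)[C@@H]1CC[C@](C)(O)[C@H]2CC[C@@H](C)CC(=O)OCC[Si](C)(C)C | intermediate
17 | 2-(trimethylsilyl)ethyl (4S,5S,8S,9S,10R,13R)-8,18-dihydroxylabdan-15-oate | OC[C@@]1(C)CCC[C@]2(C)[C@@H]1CC[C@](C)(O)[C@H]2CC[C@@H](C)CC(=O)OCC[Si](C)(C)C | intermediate
18 | 3-methylbut-2-enoic acid (senecioic acid) | CC(C)=CC(=O)O | starting material
19 | 2-(trimethylsilyl)ethyl (4S,5S,8S,9S,10R,13R)-8-hydroxy-18-[(3-methylbut-2-enoyl)oxy]labdan-15-oate | CC(C)=CC(=O)OC[C@@]1(C)CCC[C@]2(C)[C@@H]1CC[C@](C)(O)[C@H]2CC[C@@H](C)CC(=O)OCC[Si](C)(C)C | intermediate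
20 | tetrabutylammonium (4S,5S,8S,9S,10R,13R)-8-hydroxy-18-[(3-methylbut-2-enoyl)oxy]labdan-15-oate | CC(C)=CC(=O)OC[C@@]1(C)CCC[C@]2(C)[C@@H]1CC[C@](C)(O)[C@H]2CC[C@@H](C)CC(=O)[O-].CCCC[N+](CCCC)(CCCC)CCCC | intermediate (not isolated)
21 | (4S,5S,8S,9S,10R,13R)-8-hydroxy-18-[(3-methylbut-2-enoyl)oxy]labdan-15-oic acid | CC(C)=CC(=O)OC[C@@]1(C)CCC[C@]2(C)[C@@H]1CC[C@](C)(O)[C@H]2CC[C@@H](C)CC(=O)O | target

Total steps: 14. Longest linear sequence: 11 (steps 1–6 and 10–14); steps 7–9 are a side branch of 3.

Steps most likely to fail: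

Step 11. The ketyl may add too slowly to the hindered, trisubstituted acceptor, so that the ketone or the vinyl sulfone is simply reduced, or the addition may show poor facial selectivity at C8.

Step 3. Ozone may attack the trialkylbenzene ring slowly and oxidise the benzylic C–H bonds in competition, so that the degradation stops at ketones or loses the future C8. Fallback, from 3 and back at 4: the ring would first be made electron-rich. Friedel–Crafts acetylation (AcCl, AlCl3) would give the 12-acetyl compound F1 (abietane numbering), Baeyer–Villiger oxidation (mCPBA) the aryl acetate F2, and brief methanolysis (K2CO3, MeOH, 0 °C; the aryl ester is cleaved first) the phenol F3. Its phenolic ring is cleaved by ozone at −78 °C, and H2O2 work-up would give 4.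

Step 10. The α-branched phosphonate carbanion may add slowly and reversibly to the α-quaternary aldehyde, and on heating enolisation of the methyl ketone or conjugate addition of the carboxylate to the product may take over. Fallback, from 7 and back at 16 by way of 15: the unbranched phosphonate 12 (NaH, THF) would give the (E)-vinyl sulfone F4, and SmI2/MeOH would close ring B to the C11 sulfone F5, which lacks the side chain. Its trianion (LiN(iPr)2, 3.3 equiv, THF–HMPA) would be alkylated at C11 with iodide 11 to give 15, which SmI2/HMPA would desulfonylate to 16 as in step 11.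

Further compounds
F1 | step 3 | 12-acetyldehydroabietyl acetate (abietane numbering) | CC(C)c1c(C(C)=O)cc2c(c1)CC[C@@H]1[C@]2(C)CCC[C@@]1(C)COC(C)=O
F2 | step 3 | 12-acetoxydehydroabietyl acetate | CC(C)c1c(OC(C)=O)cc2c(c1)CC[C@@H]1[C@]2(C)CCC[C@@]1(C)COC(C)=O
F3 | step 3 | 12-hydroxydehydroabietyl acetate | CC(C)c1c(O)cc2c(c1)CC[C@@H]1[C@]2(C)CCC[C@@]1(C)COC(C)=O
F4 | step 10 | (1S,2S,3R)-1,3-dimethyl-2-(3-oxobutyl)-3-[(E)-2-(phenylsulfonyl)ethenyl]cyclohexane-1-carboxylic acid | CC(=O)CC[C@@H]1[C@](C(=O)O)(C)CCC[C@@]1(C)/C=C/S(=O)(=O)c1ccccc1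
F5 | step 10 | (4S,5S,8S,9S,10R)-8-hydroxy-11-(phenylsulfonyl)-12,13,14,15,16-pentanorlabdan-18-oic acid | OC(=O)[C@@]1(C)CCC[C@]2(C)[C@@H]1CC[C@](C)(O)[C@H]2CS(=O)(=O)c1ccccc1
A1 | direct plan | methyl (3R,6E,10E,14R,15R)-14,15-epoxy-3,7,11,15-tetramethyl-16-[(3-methylbut-2-enoyl)oxy]hexadeca-6,10-dienoate | CC(C)=CC(=O)OC[C@@]1(C)O[C@@H]1CC/C(C)=C/CC/C(C)=C/CC[C@@H](C)CC(=O)OC
A2 | direct plan | methyl (3R,4S,5S,9R,10S,13R)-3-hydroxy-18-[(3-methylbut-2-enoyl)oxy]labd-8(17)-en-15-oate | CC(C)=CC(=O)OC[C@@]1(C)[C@H](O)CC[C@]2(C)[C@@H]1CCC(=C)[C@H]2CC[C@@H](C)CC(=O)OC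
A3 | direct plan | methyl (4S,5S,9R,10S,13R)-18-[(3-methylbut-2-enoyl)oxy]labd-8(17)-en-15-oate | CC(C)=CC(=O)OC[C@@]1(C)CCC[C@]2(C)[C@@H]1CCC(=C)[C@H]2CC[C@@H](C)CC(=O)OC
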